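**Strategy.** The seven-membered carbocycle (C1, C5–C10) is never closed as such: the 1,5-relationship of the C4 and C9 oxygens across the ring-fusion bond C1–C5 marks it as a de Mayo product. A lactone-fused cyclopentane holding C5–C9 (from Grieco lactone) carries a hex-4-enoyl chain on C5 and an enol carbonate at C9. Intramolecular [2+2] photocycloaddition joins C1–C5 and C9–C10; hydrogenolysis frees the cyclobutanol, whose retro-aldol cleavage of C5–C9 releases the strain. One operation thus builds ring A and inserts C1 and C10 into the five-membered ring. The bridging enol ether, the α-methylene lactone and the two esters follow from the resulting 4,9-dione.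

Key step: step 9

Remark: atoms carry guaianolide numbers throughout (ring A = C1–C5; seven-membered ring = C1, C5–C10; C11–C13 = lactone carbons; C14 = enol-ether CH; C15 = CH2OH); α is the face of H-1 and H-5 in the target; compounds 1, 7, 8, 22 and all reagents are taken as commercially available.

**Step 1**
Reactants: 1 (1R,5S)-2-oxabicyclo[3.3.0]oct-6-en-3-one (Grieco lactone; O on C8, CH2C(=O) on C7, alkene C5=C6)
Product: 2 C9 allylic alcohol of the Grieco lactone
Conditions: SeO2 (0.5 equiv), t-BuOOH, CH2Cl2, 23 °C
Reagents that add atoms: selenium dioxide O=[Se]=O; tert-butyl hydroperoxide CC(C)(C)OO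
Why: Sharpless SeO2/t-BuOOH allylic hydroxylation (ene reaction then [2,3]-shift) should oxidise the allylic CH2 (C9) in preference to the ring-fusion methine and leave the alkene at C5=C6; the new carbinol centre is removed in step 2.

**Step 2**
Reactants: 2 C9 allylic alcohol
Product: 3 enone lactone (C9 ketone conjugated to C5=C6)
Conditions: Dess–Martin periodinane, CH2Cl2, 23 °C
Reagents that add atoms: none
Why: Dess–Martin oxidation of the allylic alcohol should give the cyclopentenone without touching the cis-fused lactone, which locks C7 and C8.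

**Step 3**
Reactants: 3 enone lactone
Product: 5 6α-hydroxy ketone lactone, via boronate 4 (not isolated)
Conditions: B2pin2, CuCl (5 mol %), Xantphos, NaOt-Bu (10 mol %), MeOH, THF, 23 °C; then NaBO3·4H2O, THF/H2O, 23 °C
Reagents that add atoms: bis(pinacolato)diboron CC1(C)OB(OC1(C)C)B1OC(C)(C)C(C)(C)O1 (boron of 4); sodium perborate [Na+].[O-]OB=O (oxygen of 5)
Why: Copper-catalysed conjugate borylation should deliver boron to C6 on the convex face, anti to the lactone ring, and perborate oxidation proceeds with retention, which sets the 6α oxygen.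

**Step 4**
Reactants: 5 6α-hydroxy ketone lactone
Product: 6 6α-triethylsilyloxy ketone lactone
Conditions: Et3SiCl, imidazole, CH2Cl2, 0 °C
Reagents that add atoms: chlorotriethylsilane CC[Si](Cl)(CC)CC
Why: Silylation under weakly basic conditions should protect the β-hydroxy ketone before it can dehydrate.

**Step 5**
Reactants: 7 pent-4-enal; 8 acrolein dimethyl acetal (3 equiv)
Product: 9 (E)-6,6-dimethoxyhex-4-enal
Conditions: second-generation Grubbs catalyst RuCl2(=CHPh)(H2IMes)(PCy3) (2 mol %), CH2Cl2, 40 °C
Reagents that add atoms: none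
Why: Olefin cross-metathesis of a terminal alkene with an acrolein acetal should be E-selective, driven by loss of ethene.

**Step 6**
Reactants: 6 6α-triethylsilyloxy ketone lactone; 9 (E)-6,6-dimethoxyhex-4-enal
Product: 10 C5 aldol adduct
Conditions: LDA, THF, −78 °C; then 9, −78 °C; AcOH quench at −78 °C
Reagents that add atoms: none
Why: The kinetic lithium enolate forms at the unhindered CH2 (C5) and undergoes aldol addition at −78 °C, too cold for loss of the β-silyloxy group; the new centres at C5 and the carbinol carbon are erased in steps 7 and 9.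

**Step 7**
Reactants: 10 C5 aldol adduct
Product: 11 2-acylcyclopentanone (C4/C9 β-diketone)
Conditions: Dess–Martin periodinane, pyridine, CH2Cl2, 0 °C
Reagents that add atoms: none
Why: Buffered Dess–Martin oxidation of the β-hydroxy ketone should give the enolised β-diketone without acid or base strong enough to expel the 6-silyloxy group.

**Step 8**
Reactants: 11 β-diketone
Product: 12 enol benzyl carbonate (C5=C9, carbonate oxygen on C9)
Conditions: ClCO2Bn, pyridine, CH2Cl2, 0 °C
Reagents that add atoms: benzyl chloroformate O=C(Cl)OCc1ccccc1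
Why: O-Acylation of the chelated enol, as with other 2-acylcyclopentanones, should place the carbonate on the ring oxygen and fix the enone double bond at C5=C9; the exocyclic isomer suffers allylic strain with the 6-silyloxy group and can equilibrate by acyl transfer.

**Step 9**
Reactants: 12 enol benzyl carbonate
Product: 15 cis-fused hydroazulene-4,9-dione 8,12-lactone, via photoadduct 13 (not isolated), via cyclobutanol 14 (not isolated)
Conditions: hν (medium-pressure Hg lamp, Pyrex, λ > 300 nm), EtOAc, 10 °C; then H2 (1 atm), Pd/C, same flask, 23 °C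
Reagents that add atoms: none
Why: Excitation of the β-acyloxy enone gives a triplet that adds to the tethered alkene: C5 bonds to C1 first in a five-membered closure (rule of five), which closes ring A, and the 1,4-biradical collapses by forming C9–C10, the straight mode of 1,6-dien-3-ones. Hydrogenolysis of the benzyl carbonate then gives cyclobutanol 14, a strained β-hydroxy ketone that fragments by retro-aldol cleavage of C5–C9, so the five-membered ring C5–C9 becomes the seven-membered ring by insertion of C1 and C10; the closest known reaction type is the intramolecular de Mayo reaction of 2-acylcyclopentanone enol carbonates to hydroazulenediones. The cis-fused lactone shields the β face of the cyclopentene, so the alkene should add on the convex α face, and H-1, which is endo on the cyclobutane, ends α in 15; C10 forms as epimers, which does not matter because it becomes sp2 in step 12. C5 is set by ketonisation of the C4 enol on the face of H-1 and by equilibration to the cis ring junction with C4 anti to the 6α-silyloxy group. The step needs the regiochemistry C5–C1/C9–C10 and not a crossed adduct, secured by the three-atom tether through the C4 carbonyl and by the enol double bond fixed at C5=C9, and it needs a neutral fragmentation, secured by hydrogenolysis, so that the silyloxy group β to the new C4 ketone is not eliminated.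

**Step 10**
Reactants: 15 hydroazulene-4,9-dione
Product: 17 4β,15-diol, via silane 16 (not isolated)
Conditions: (i-PrO)Me2SiCH2MgCl, CeCl3, THF, −78 °C; then 30% H2O2, KHCO3, MeOH/THF, 40 °C
Reagents that add atoms: (isopropoxydimethylsilyl)methylmagnesium chloride CC(C)O[Si](C)(C)C[Mg]Cl; hydrogen peroxide OO
Why: Tamao's hydroxymethyl-anion equivalent should add to the less hindered cyclopentanone C4 (the C9 ketone has two tertiary α-carbons) from the convex face, cis to H-5, placing C15 α and the C4 oxygen β; Tamao oxidation of the C–Si bond then gives the primary alcohol.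

**Step 11**
Reactants: 17 4β,15-diol
Product: 18 15-O-TBDPS ether
Conditions: t-BuPh2SiCl, imidazole, DMAP (cat.), CH2Cl2, 23 °C
Reagents that add atoms: tert-butyl(chloro)diphenylsilane CC(C)(C)[Si](Cl)(c1ccccc1)c1ccccc1
Why: The primary hydroxyl is silylated selectively over the tertiary one, which keeps C15–OH out of the acetal chemistry of step 12.

**Step 12**
Reactants: 18 15-O-TBDPS ether
Product: 19 tricyclic vinylogous ester (C4–O–C14=C10–C9=O)
Conditions: PPTS (cat.), 5 Å molecular sieves, toluene, 80 °C
Reagents that add atoms: none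
Why: Acid-catalysed intramolecular transacetalisation by the 4β-hydroxyl (possible because C4–O and C1–C10 are cis) followed by loss of the second methanol with the acidic C10–H should give the bridged β-alkoxy enone, both C10 epimers converging.

**Step 13**
Reactants: 19 tricyclic vinylogous ester
Product: 20 C11 dimethylaminomethyl lactone (Mannich base)
Conditions: LDA, THF, −78 °C; then CH2=NMe2+ I−, −78 → 0 °C
Reagents that add atoms: N,N-dimethylmethyleneiminium iodide C=[N+](C)C.[I-]
Why: The lactone CH2 is deprotonated kinetically (the C8 methine is hindered and locked by the cis-fused lactone) and the enolate undergoes a Mannich reaction with Eschenmoser's salt; the β-amino lactone is a masked α-methylene lactone and the C11 configuration is irrelevant.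

**Step 14**
Reactants: 20 Mannich base lactone
Product: 21 8β-hydroxy N-methoxy-N-methyl amide
Conditions: MeNH(OMe)·HCl, AlMe3, CH2Cl2, 0 → 23 °C; aqueous Rochelle salt
Reagents that add atoms: N,O-dimethylhydroxylamine hydrochloride CNOC.Cl
Why: Weinreb aminolysis of the strained cis-fused γ-lactone by the aluminium amide should cleave the acyl–O8 bond and free the 8β-hydroxyl without touching C8; the vinylogous ester and the silyl ethers are poorer electrophiles.

**Step 15**
Reactants: 21 8β-hydroxy amide; 22 angelic acid
Product: 24 8β-angelate, via mixed anhydride 23 (not isolated)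
Conditions: 22, 2,4,6-trichlorobenzoyl chloride, Et3N, toluene, 23 °C; then 21, DMAP, 23 → 50 °C
Reagents that add atoms: none
Why: Yamaguchi esterification of the hindered secondary alcohol through the mixed anhydride should transfer the angeloyl group with its Z double bond intact; the amide does not relactonise under these basic conditions.

**Step 16**
Reactants: 24 8β-angelate
Product: 26 6α,12-lactone, via hydroxy amide 25 (not isolated)
Conditions: HF·pyridine, pyridine, THF, 0 °C; then PPTS (cat.), toluene, 50 °C
Reagents that add atoms: none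
Why: Buffered HF·pyridine cleaves the secondary triethylsilyl ether in the presence of the primary TBDPS ether, and the freed 6α-hydroxyl displaces N,O-dimethylhydroxylamine from the amide to close the trans-fused γ-lactone.

**Step 17**
Reactants: 26 6α,12-lactone (9-ketone)
Product: 27 9β-alcohol
Conditions: NaBH4, CeCl3·7H2O, MeOH, −40 °C; Et3N-buffered work-up
Reagents that add atoms: none
Why: Luche reduction gives 1,2-reduction of the vinylogous ester carbonyl; hydride should attack anti to the 8β-angeloyloxy group and the β-disposed oxa-bridge, from the α face, giving the 9β-alcohol, while lactone, angelate and amine are untouched.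

**Step 18**
Reactants: 27 9β-alcohol
Product: 28 9α-acetate
Conditions: AcOH, PPh3, DIAD, toluene, 0 → 23 °C
Reagents that add atoms: acetic acid CC(=O)O
Why: Mitsunobu esterification replaces the activated 9β oxygen by acetate with inversion; should the allylic, enol-ether-stabilised centre ionise instead, the cis 8β-angeloyloxy group can bridge only on the β face, so acetate still enters from the α face and the 8β,9α-trans diester results.

**Step 19**
Reactants: 28 9α-acetate
Product: 30 α-methylene lactone silyl ether, via ammonium iodide 29 (not isolated)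
Conditions: MeI, MeCN, 23 °C; then aqueous NaHCO3, EtOAc, 23 °C
Reagents that add atoms: none
Why: Quaternisation of the Mannich base and E1cB (Hofmann-type) elimination of trimethylamine under bicarbonate should unveil the α-methylene lactone without affecting the esters or the enol ether.

**Step 20**
Reactants: 30 α-methylene lactone silyl ether
Product: 31 target CNP0073339.2
Conditions: HF·pyridine, pyridine, THF, 0 → 23 °C
Reagents that add atoms: none
Why: Pyridine-buffered HF·pyridine removes the primary TBDPS ether; the buffered medium should spare the acid-labile 3-acyloxy enol ether, the esters and the methylene lactone.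

**Compound list**

1 | (1R,5S)-2-oxabicyclo[3.3.0]oct-6-en-3-one (Grieco lactone) | O=C1O[C@@H]2CC=C[C@@H]2C1 | starting material
2 | 8-hydroxy derivative of 1 (C9–OH, epimers) | O=C1O[C@@H]2C(O)C=C[C@@H]2C1 | intermediate
3 | cis-2-oxabicyclo[3.3.0]oct-6-ene-3,8-dione (enone lactone) | O=C1O[C@@H]2C(=O)C=C[C@@H]2C1 | intermediate
4 | 6α-(pinacolboryl) ketone lactone | O=C1O[C@@H]2C(=O)C[C@@H](B3OC(C)(C)C(C)(C)O3)[C@@H]2C1 | intermediate
5 | 6α-hydroxy ketone lactone | O=C1O[C@@H]2C(=O)C[C@@H](O)[C@@H]2C1 | intermediate
6 | 6α-(triethylsilyloxy) ketone lactone | O=C1O[C@@H]2C(=O)C[C@@H](O[Si](CC)(CC)CC)[C@@H]2C1 | intermediate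
7 | pent-4-enal | C=CCCC=O | starting material
8 | acrolein dimethyl acetal (3,3-dimethoxyprop-1-ene) | C=CC(OC)OC | starting material
9 | (E)-6,6-dimethoxyhex-4-enal | O=CCC/C=C/C(OC)OC | intermediate
10 | C5 aldol adduct of 6 and 9 (epimers at C5 and the carbinol carbon) | O=C1O[C@@H]2C(=O)C(C(O)CC/C=C/C(OC)OC)[C@@H](O[Si](CC)(CC)CC)[C@@H]2C1 | intermediate
11 | 5-[(E)-6,6-dimethoxyhex-4-enoyl] β-diketone (drawn as keto form) | O=C1O[C@@H]2C(=O)C(C(=O)CC/C=C/C(OC)OC)[C@@H](O[Si](CC)(CC)CC)[C@@H]2C1 | intermediate
12 | ring enol benzyl carbonate of 11 (C5=C9) | O=C1O[C@@H]2C(OC(=O)OCc3ccccc3)=C(C(=O)CC/C=C/C(OC)OC)[C@@H](O[Si](CC)(CC)CC)[C@@H]2C1 | intermediate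
13 | cyclobutane photoadduct (5-4-5 tricycle on the lactone; C10 epimers) | O=C1O[C@@H]2[C@@]3(OC(=O)OCc5ccccc5)C(C(OC)OC)[C@@H]4CCC(=O)[C@]34[C@@H](O[Si](CC)(CC)CC)[C@@H]2C1 | intermediate
14 | cyclobutanol from 13 | O=C1O[C@@H]2[C@@]3(O)C(C(OC)OC)[C@@H]4CCC(=O)[C@]34[C@@H](O[Si](CC)(CC)CC)[C@@H]2C1 | intermediate
15 | 1αH,5αH-hydroazulene-4,9-dione, 8β,12-lactone, 6α-OTES, 10-dimethoxymethyl (C10 epimers) | O=C1O[C@@H]2C(=O)C(C(OC)OC)[C@@H]3CCC(=O)[C@@H]3[C@@H](O[Si](CC)(CC)CC)[C@@H]2C1 | intermediate
16 | 4β-hydroxy-4α-[(isopropoxydimethylsilyl)methyl] adduct | O=C1O[C@@H]2C(=O)C(C(OC)OC)[C@@H]3CC[C@@](O)(C[Si](C)(C)OC(C)C)[C@@H]3[C@@H](O[Si](CC)(CC)CC)[C@@H]2C1 | intermediate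
17 | 4β,15-diol | O=C1O[C@@H]2C(=O)C(C(OC)OC)[C@@H]3CC[C@@](O)(CO)[C@@H]3[C@@H](O[Si](CC)(CC)CC)[C@@H]2C1 | intermediate
18 | 15-O-TBDPS 4β-alcohol | O=C1O[C@@H]2C(=O)C(C(OC)OC)[C@@H]3CC[C@@](O)(CO[Si](c4ccccc4)(c4ccccc4)C(C)(C)C)[C@@H]3[C@@H](O[Si](CC)(CC)CC)[C@@H]2C1 | intermediate
19 | tricyclic vinylogous ester (4β,14-epoxy-10(14)-en-9-one), 8β,12-lactone | O=C1O[C@@H]2C(=O)C3=CO[C@@]4(CO[Si](c5ccccc5)(c5ccccc5)C(C)(C)C)CC[C@@H]3[C@H]4[C@@H](O[Si](CC)(CC)CC)[C@@H]2C1 | intermediate
20 | 11-(dimethylaminomethyl) derivative of 19 (C11 epimers) | O=C1O[C@@H]2C(=O)C3=CO[C@@]4(CO[Si](c5ccccc5)(c5ccccc5)C(C)(C)C)CC[C@@H]3[C@H]4[C@@H](O[Si](CC)(CC)CC)[C@@H]2C1CN(C)C | intermediate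
21 | 8β-hydroxy N-methoxy-N-methyl amide | CON(C)C(=O)C(CN(C)C)[C@@H]1[C@H](O)C(=O)C2=CO[C@@]3(CO[Si](c4ccccc4)(c4ccccc4)C(C)(C)C)CC[C@@H]2[C@H]3[C@H]1O[Si](CC)(CC)CC | intermediate
22 | angelic acid ((Z)-2-methylbut-2-enoic acid) | OC(=O)/C(C)=C\C | starting material
23 | angelic 2,4,6-trichlorobenzoic anhydride | O=C(OC(=O)/C(C)=C\C)c1c(Cl)cc(Cl)cc1Cl | intermediate
24 | 8β-angelate of 21 | CON(C)C(=O)C(CN(C)C)[C@@H]1[C@H](OC(=O)/C(C)=C\C)C(=O)C2=CO[C@@]3(CO[Si](c4ccccc4)(c4ccccc4)C(C)(C)C)CC[C@@H]2[C@H]3[C@H]1O[Si](CC)(CC)CC | intermediate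
25 | 6α-hydroxy amide from 24 | CON(C)C(=O)C(CN(C)C)[C@@H]1[C@H](OC(=O)/C(C)=C\C)C(=O)C2=CO[C@@]3(CO[Si](c4ccccc4)(c4ccccc4)C(C)(C)C)CC[C@@H]2[C@H]3[C@H]1O | intermediate
26 | trans-fused 6α,12-lactone, 8β-angelate, 9-ketone | CN(C)CC1C(=O)O[C@H]2[C@H]1[C@H](OC(=O)/C(C)=C\C)C(=O)C1=CO[C@@]3(CO[Si](c4ccccc4)(c4ccccc4)C(C)(C)C)CC[C@@H]1[C@@H]23 | intermediate
27 | 9β-alcohol | CN(C)CC1C(=O)O[C@H]2[C@H]1[C@H](OC(=O)/C(C)=C\C)[C@H](O)C1=CO[C@@]3(CO[Si](c4ccccc4)(c4ccccc4)C(C)(C)C)CC[C@@H]1[C@@H]23 | intermediate
28 | 9α-acetate | CN(C)CC1C(=O)O[C@H]2[C@H]1[C@H](OC(=O)/C(C)=C\C)[C@@H](OC(C)=O)C1=CO[C@@]3(CO[Si](c4ccccc4)(c4ccccc4)C(C)(C)C)CC[C@@H]1[C@@H]23 | intermediate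
29 | trimethylammonium iodide of 28 | C[N+](C)(C)CC1C(=O)O[C@H]2[C@H]1[C@H](OC(=O)/C(C)=C\C)[C@@H](OC(C)=O)C1=CO[C@@]3(CO[Si](c4ccccc4)(c4ccccc4)C(C)(C)C)CC[C@@H]1[C@@H]23.[I-] | intermediate
30 | 15-O-TBDPS ether of the target | C=C1C(=O)O[C@H]2[C@H]1[C@H](OC(=O)/C(C)=C\C)[C@@H](OC(C)=O)C1=CO[C@@]3(CO[Si](c4ccccc4)(c4ccccc4)C(C)(C)C)CC[C@@H]1[C@@H]23 | intermediate
31 | CNP0073339.2 | C=C1C(=O)O[C@H]2[C@H]1[C@H](OC(=O)/C(C)=C\C)[C@@H](OC(C)=O)C1=CO[C@@]3(CO)CC[C@@H]1[C@@H]23 | target

**Count.** Total: 20 steps. Longest linear sequence: 19 steps (steps 1–4 and 6–20, from 1).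

**Steps most likely to fail**

Step 9. What may go wrong: a photo-Fries acyl shift of the enol carbonate, cycloaddition on the concave face, or (from step 8) acylation of the exocyclic enol oxygen, which would lead to a crossed adduct. Fallback, setting out from diketone 11 and returning at dione 15: the carbonate is dropped and the chelated enol of 11 is irradiated itself (Pyrex, MeCN), the classical de Mayo reaction of a free β-diketone. Both enol tautomers begin with the same C5–C1 bond, and the hydroxy-substituted biradical closes to the less strained bicyclo[3.2.0] system. Cyclobutanol 14 then forms without any O-acylation and fragments as it forms to 15; no new compound is made.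

Step 14. What may go wrong: attack of the amide nucleophile on the vinylogous ester with opening of the oxa-bridge, or relactonisation of the hydroxy amide before acylation. Fallback, setting out from Mannich base 20 and returning at lactone 26: the lactone is saponified (LiOH, THF/H2O, 0 °C) and the cold, just-neutralised hydroxy acid is esterified at once with TMSCHN2 to the 8β-hydroxy methyl ester F1. Yamaguchi esterification with angelic acid gives the angelate methyl ester F2. HF·pyridine then PPTS removes the triethylsilyl group and closes the 6α,12-lactone with loss of methanol, giving 26.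

Step 18. What may go wrong: allylic transposition of the activated alcohol (acetate entering at C14 with shift of the double bond, a Ferrier-type process) or elimination instead of inversion at C9.

**Further compounds**

F0 | step 9 | none | none
F1 | step 14 | 8β-hydroxy methyl ester (opened lactone) | COC(=O)C(CN(C)C)[C@@H]1[C@H](O)C(=O)C2=CO[C@@]3(CO[Si](c4ccccc4)(c4ccccc4)C(C)(C)C)CC[C@@H]2[C@H]3[C@H]1O[Si](CC)(CC)CC
F2 | step 14 | 8β-angelate methyl ester | COC(=O)C(CN(C)C)[C@@H]1[C@H](OC(=O)/C(C)=C\C)C(=O)C2=CO[C@@]3(CO[Si](c4ccccc4)(c4ccccc4)C(C)(C)C)CC[C@@H]2[C@H]3[C@H]1O[Si](CC)(CC)CC
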